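**Plan**

1. Flavan numbering (O1, C2 to C8a) is used for both halves; fragment A is the half without C-methyl, fragment B the 6-methyl half.
2. Retrosynthesis: cut first the bond between the bridge CH2 and C8 of fragment B, then the C2–C3 bond of the pyran ring in each flavan, which leads back to two benzyl 2-ethynylaryl ethers.
3. Enabling feature: in such an ether the benzylic C–H of the O1-benzyl group (future C2) lies 1,5 to the alkyne carbon that becomes C4 (path C2–O1–C8a–C4a–C4); the 5,7,8a-trioxygenated benzene ring makes C4 the cationic end of a gold-bound alkyne, and O1 plus the phenyl ring stabilise an oxocarbenium ion at C2.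
4. Forward, fragment A: methyl 2,4,6-trihydroxybenzoate (its ester carbon is the later bridge carbon) is 4-O-methylated, formylated, benzylated and converted to the alkyne; a gold-catalysed hydride shift/cyclisation closes the pyran ring; hydrogenation and ester reduction follow.
5. Fragment B is made the same way from 2,4,6-trihydroxytoluene; the two flavans are joined last by ortho-quinone methide alkylation of fragment B at its only free ring position, C8.
6. Stereochemistry: each C2 (S) centre is set by the chiral bisphosphine–gold catalyst during C2–C3 bond formation and is not touched afterwards; joining two enriched fragments turns residual minor enantiomers into separable diastereomers.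

Key step: step 5

**Route**

Step 1
Reactants: 1 methyl 2,4,6-trihydroxybenzoate
Product: 2 methyl 2,6-dihydroxy-4-methoxybenzoate
Conditions: MeOH (1.05 equiv), PPh3, diisopropyl azodicarboxylate, THF, 0 °C to rt
Reagents that add atoms: methanol CO
Why: Mitsunobu etherification should be selective for the 4-hydroxyl because the two ortho hydroxyls are hydrogen-bonded to the ester and are much less acidic and nucleophilic.

Step 2
Reactants: 2 methyl 2,6-dihydroxy-4-methoxybenzoate
Product: 4 methyl 3-formyl-2,6-dihydroxy-4-methoxybenzoate, via iminium chloride 3 (not isolated)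
Conditions: POCl3, DMF, MeCN, 0 °C to rt; then H2O, 50 °C
Reagents that add atoms: N,N-dimethylformamide CN(C)C=O; water O
Why: Vilsmeier–Haack formylation attacks one of the two symmetry-equivalent free ring positions and should stop after one formyl group because the product ring is deactivated.

Step 3
Reactants: 4 methyl 3-formyl-2,6-dihydroxy-4-methoxybenzoate
Product: 5 methyl 2,6-bis(benzyloxy)-3-formyl-4-methoxybenzoate
Conditions: BnBr (2.6 equiv), K2CO3, cat. Bu4NI, DMF, 60 °C
Reagents that add atoms: benzyl bromide BrCc1ccccc1
Why: Williamson etherification of both phenols under forcing conditions installs the benzyl group that becomes C2 and its phenyl ring (on the oxygen between ester and formyl group) and a benzyl protecting group on the future 7-hydroxyl.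

Step 4
Reactants: 5 methyl 2,6-bis(benzyloxy)-3-formyl-4-methoxybenzoate
Product: 6 methyl 2,6-bis(benzyloxy)-3-ethynyl-4-methoxybenzoate
Conditions: dimethyl (1-diazo-2-oxopropyl)phosphonate, K2CO3, MeOH–THF, 0 °C to rt
Reagents that add atoms: dimethyl (1-diazo-2-oxopropyl)phosphonate COP(=O)(OC)C(=[N+]=[N-])C(C)=O
Why: Ohira–Bestmann homologation converts the hindered aryl aldehyde into the terminal alkyne under mild base that leaves the methyl ester and the benzyl ethers intact.

Step 5
Reactants: 6 methyl 2,6-bis(benzyloxy)-3-ethynyl-4-methoxybenzoate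
Product: 7 methyl (2S)-7-(benzyloxy)-5-methoxy-2-phenyl-2H-chromene-8-carboxylate
Conditions: (DTBM-SEGPHOS)(AuCl)2 (2.5 mol %, whichever enantiomer leads to the 2S chromene), AgNTf2 (5 mol %), 4 Å MS, ClCH2CH2Cl, 40 °C
Reagents that add atoms: none
Why: Proposed new method: the cationic monovalent gold complex binds the terminal alkyne of 6 with the metal on the terminal carbon (future C3) and the positive charge on the aryl-bound carbon (future C4), which the ortho and para alkoxy groups of ring A stabilise; a through-space 1,5-hydride shift from the benzylic CH2 of the neighbouring benzyloxy group (future C2) to C4 then gives a (Z)-vinyl-gold unit and an O1-aryl oxocarbenium ion, and attack of the gold-bearing C3 on C2 forms the C2–C3 bond and releases the catalyst, so the whole process is a proton-free cycloisomerisation. The closest known reaction types are the gold- and platinum-catalysed 1,5-hydride shift/cyclisation (hydroalkylation) of alkynyl ethers and the enantioselective gold-catalysed carboalkoxylation of alkynes, in which a vinyl-gold species carrying a chiral bisphosphine adds to a tethered oxocarbenium ion. The pyran ring closes in the 6-endo-trig mode, since both the C2=O1 oxocarbenium bond and the C3=C4 vinyl-gold bond lie inside the new ring. C2 is the only new stereocentre and is set by the chiral bisphosphine on the gold atom attached to C3, which selects one face of the planar oxocarbenium ion (both enantiotopic benzylic hydrogens lead to the same ion); the ligand antipode that gives 2S is used. The step needs hydride transfer from the OCH2Ph group and not from the OCH3 group on the other ortho position, and it must outrun attack of the ether oxygen or of the benzyl phenyl ring on the alkyne; the first is secured by the phenyl group, which makes the benzylic oxocarbenium ion far more stable than a methylene one, the others by the polarisation of the alkyne, which puts the electrophilic carbon C4 out of reach of O1, by the ortho ester, which lowers the nucleophilicity of O1, and by the six-membered geometry of the hydride transfer.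

Step 6
Reactants: 7 methyl (2S)-7-(benzyloxy)-5-methoxy-2-phenyl-2H-chromene-8-carboxylate
Product: 8 methyl (2S)-7-hydroxy-5-methoxy-2-phenyl-3,4-dihydro-2H-chromene-8-carboxylate
Conditions: H2 (1 atm), 10% Pd/C, EtOAc–MeOH, rt
Reagents that add atoms: none
Why: Heterogeneous catalytic hydrogenation should saturate the C3=C4 bond and hydrogenolyse the 7-O-benzyl ether in one operation, while C2 is not involved and the O1–C2 bond is expected to survive as it does in debenzylations of benzylated flavans.

Step 7
Reactants: 8 methyl (2S)-7-hydroxy-5-methoxy-2-phenyl-3,4-dihydro-2H-chromene-8-carboxylate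
Product: 9 (2S)-8-(hydroxymethyl)-5-methoxy-2-phenyl-3,4-dihydro-2H-chromen-7-ol
Conditions: LiAlH4 (2.5 equiv), THF, 0 °C to rt; then H2O at 0 °C; crude product used at once
Reagents that add atoms: none
Why: Hydride reduction of the salicylate ester gives the 2-hydroxybenzyl alcohol, an ortho-quinone methide precursor in which the former ester carbon is the future bridge carbon on C8.

Step 8
Reactants: 10 2,4,6-trihydroxytoluene (2-methylbenzene-1,3,5-triol)
Product: 12 2,4,6-trihydroxy-3-methylbenzaldehyde, via iminium chloride 11 (not isolated)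
Conditions: POCl3, DMF, EtOAc, 0 °C to rt; then H2O, 50 °C
Reagents that add atoms: N,N-dimethylformamide CN(C)C=O; water O
Why: Vilsmeier–Haack formylation of the symmetric methylphloroglucinol, whose two free positions are equivalent, should give a single mono-aldehyde.

Step 9
Reactants: 12 2,4,6-trihydroxy-3-methylbenzaldehyde
Product: 14 4,6-bis(benzyloxy)-2-methoxy-3-methylbenzaldehyde, via bis-benzyl ether 13 (not isolated)
Conditions: BnBr (2.05 equiv), K2CO3, DMF, 0 °C to rt; then MeI (3 equiv), 50 °C
Reagents that add atoms: benzyl bromide BrCc1ccccc1; iodomethane CI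
Why: In this one-flask sequential Williamson etherification the para hydroxyl and the ortho hydroxyl next to the ring hydrogen should react first with benzyl bromide, leaving the chelated, hindered hydroxyl between the formyl and C-methyl groups for methyl iodide, which places the methoxy group at the future C5.

Step 10
Reactants: 14 4,6-bis(benzyloxy)-2-methoxy-3-methylbenzaldehyde
Product: 15 1,5-bis(benzyloxy)-2-ethynyl-3-methoxy-4-methylbenzene
Conditions: dimethyl (1-diazo-2-oxopropyl)phosphonate, K2CO3, MeOH–THF, 0 °C to rt
Reagents that add atoms: dimethyl (1-diazo-2-oxopropyl)phosphonate COP(=O)(OC)C(=[N+]=[N-])C(C)=O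
Why: Ohira–Bestmann homologation as in step 4 turns the aldehyde into the terminal alkyne without touching the ethers.

Step 11
Reactants: 15 1,5-bis(benzyloxy)-2-ethynyl-3-methoxy-4-methylbenzene
Product: 16 (2S)-7-(benzyloxy)-5-methoxy-6-methyl-2-phenyl-2H-chromene
Conditions: (DTBM-SEGPHOS)(AuCl)2 (2.5 mol %, whichever enantiomer leads to the 2S chromene), AgNTf2 (5 mol %), 4 Å MS, ClCH2CH2Cl, 40 °C
Reagents that add atoms: none
Why: Proposed new method: the same gold-catalysed 1,5-hydride shift from the benzylic C–H of the ortho benzyloxy group to the aryl-bound alkyne carbon, followed by 6-endo-trig attack of the vinyl-gold carbon on the oxocarbenium ion, closes the pyran ring of fragment B and sets C2 under control of the chiral bisphosphine on gold, the closest known reaction types being the gold-catalysed hydride shift/cyclisation of alkynyl ethers and the enantioselective gold-catalysed carboalkoxylation of alkynes.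

Step 12
Reactants: 16 (2S)-7-(benzyloxy)-5-methoxy-6-methyl-2-phenyl-2H-chromene
Product: 17 (2S)-5-methoxy-6-methyl-2-phenyl-3,4-dihydro-2H-chromen-7-ol
Conditions: H2 (1 atm), 10% Pd/C, EtOAc–MeOH, rt
Reagents that add atoms: none
Why: Catalytic hydrogenation as in step 6 should saturate C3=C4 and free the 7-hydroxyl without affecting C2.

Step 13
Reactants: 9 (2S)-8-(hydroxymethyl)-5-methoxy-2-phenyl-3,4-dihydro-2H-chromen-7-ol; 17 (2S)-5-methoxy-6-methyl-2-phenyl-3,4-dihydro-2H-chromen-7-ol
Product: 18 (2S)-8-{[(2S)-7-hydroxy-5-methoxy-6-methyl-2-phenyl-3,4-dihydro-2H-chromen-8-yl]methyl}-5-methoxy-2-phenyl-3,4-dihydro-2H-chromen-7-ol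
Conditions: 17 (2 equiv), camphorsulfonic acid (10 mol %), CH2Cl2, 0 °C to rt, slow addition of 9
Reagents that add atoms: none
Why: Mild acid turns the electron-rich 2-hydroxybenzyl alcohol 9 into an ortho-quinone methide (2-hydroxybenzyl cation) that should alkylate 17 in a Friedel–Crafts sense at C8, the only unsubstituted position of its oxygenated ring, with excess 17 and slow addition holding back self-condensation of 9 and no stereocentre being touched.

**Compound list**

1 | methyl 2,4,6-trihydroxybenzoate | COC(=O)c1c(O)cc(O)cc1O | starting material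
2 | methyl 2,6-dihydroxy-4-methoxybenzoate | COC(=O)c1c(O)cc(OC)cc1O | intermediate
3 | {[2,4-dihydroxy-6-methoxy-3-(methoxycarbonyl)phenyl]methylidene}dimethyliminium chloride (not isolated) | COC(=O)c1c(O)cc(OC)c(C=[N+](C)C)c1O.[Cl-] | intermediate
4 | methyl 3-formyl-2,6-dihydroxy-4-methoxybenzoate | COC(=O)c1c(O)cc(OC)c(C=O)c1O | intermediate
5 | methyl 2,6-bis(benzyloxy)-3-formyl-4-methoxybenzoate | COC(=O)c1c(OCc2ccccc2)cc(OC)c(C=O)c1OCc1ccccc1 | intermediate
6 | methyl 2,6-bis(benzyloxy)-3-ethynyl-4-methoxybenzoate | COC(=O)c1c(OCc2ccccc2)cc(OC)c(C#C)c1OCc1ccccc1 | intermediate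
7 | methyl (2S)-7-(benzyloxy)-5-methoxy-2-phenyl-2H-chromene-8-carboxylate | COC(=O)c1c(OCc2ccccc2)cc(OC)c2C=C[C@@H](c3ccccc3)Oc12 | intermediate
8 | methyl (2S)-7-hydroxy-5-methoxy-2-phenyl-3,4-dihydro-2H-chromene-8-carboxylate | COC(=O)c1c(O)cc(OC)c2CC[C@@H](c3ccccc3)Oc12 | intermediate
9 | (2S)-8-(hydroxymethyl)-5-methoxy-2-phenyl-3,4-dihydro-2H-chromen-7-ol | OCc1c(O)cc(OC)c2CC[C@@H](c3ccccc3)Oc12 | intermediate
10 | 2,4,6-trihydroxytoluene (2-methylbenzene-1,3,5-triol) | Cc1c(O)cc(O)cc1O | starting material
11 | [(2,4,6-trihydroxy-3-methylphenyl)methylidene]dimethyliminium chloride (not isolated) | Cc1c(O)cc(O)c(C=[N+](C)C)c1O.[Cl-] | intermediate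
12 | 2,4,6-trihydroxy-3-methylbenzaldehyde | Cc1c(O)cc(O)c(C=O)c1O | intermediate
13 | 4,6-bis(benzyloxy)-2-hydroxy-3-methylbenzaldehyde (not isolated) | Cc1c(OCc2ccccc2)cc(OCc2ccccc2)c(C=O)c1O | intermediate
14 | 4,6-bis(benzyloxy)-2-methoxy-3-methylbenzaldehyde | Cc1c(OCc2ccccc2)cc(OCc2ccccc2)c(C=O)c1OC | intermediate
15 | 1,5-bis(benzyloxy)-2-ethynyl-3-methoxy-4-methylbenzene | Cc1c(OCc2ccccc2)cc(OCc2ccccc2)c(C#C)c1OC | intermediate
16 | (2S)-7-(benzyloxy)-5-methoxy-6-methyl-2-phenyl-2H-chromene | COc1c(C)c(OCc2ccccc2)cc2O[C@H](c3ccccc3)C=Cc12 | intermediate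
17 | (2S)-5-methoxy-6-methyl-2-phenyl-3,4-dihydro-2H-chromen-7-ol | COc1c(C)c(O)cc2O[C@H](c3ccccc3)CCc12 | intermediate
18 | (2S)-8-{[(2S)-7-hydroxy-5-methoxy-6-methyl-2-phenyl-3,4-dihydro-2H-chromen-8-yl]methyl}-5-methoxy-2-phenyl-3,4-dihydro-2H-chromen-7-ol | COc1cc(O)c(Cc2c(O)c(C)c(OC)c3c2O[C@H](c2ccccc2)CC3)c2c1CC[C@@H](c1ccccc1)O2 | target

**Summary and risks**

Total step count: 13. Longest linear sequence: 8 steps (steps 1 to 7, then step 13).

Steps most likely to fail:

1. Step 5 (proposed new method). The hydride transfer from an aryl benzyl ether may be too slow; the ether oxygen or the benzyl phenyl ring may add to the activated alkyne instead; traces of water may hydrate the alkyne; facial discrimination at the oxocarbenium ion may be poor; or traces of acid may racemise the 2H-chromene. The fallback uses known chemistry and closes the pyran ring at O1–C2. It sets out from 4. Wittig olefination with (benzoylmethylene)triphenylphosphorane would give methyl 2,6-dihydroxy-4-methoxy-3-[(1E)-3-oxo-3-phenylprop-1-en-1-yl]benzoate F1. Hydrogenation of the C=C bond (H2, Pd/C, EtOAc) would give methyl 2,6-dihydroxy-4-methoxy-3-(3-oxo-3-phenylpropyl)benzoate F2. Noyori asymmetric transfer hydrogenation with RuCl[(R,R)-TsDPEN](p-cymene) and HCO2H–Et3N would give methyl 2,6-dihydroxy-3-[(3R)-3-hydroxy-3-phenylpropyl]-4-methoxybenzoate F3. Intramolecular Mitsunobu etherification (PPh3, diisopropyl azodicarboxylate), with inversion at the carbinol carbon, would then come back to the route at 8.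

2. Step 11 (proposed new method). The same processes may fail as in step 5; here O1 has no ortho ester, so attack of the ether oxygen on the alkyne is the more likely diversion. The fallback, again known chemistry, sets out from 14. Chelation-controlled cleavage of the benzyl ether ortho to the formyl group with MgBr2·OEt2 would give 4-(benzyloxy)-6-hydroxy-2-methoxy-3-methylbenzaldehyde F4. Wittig olefination with (benzoylmethylene)triphenylphosphorane would give (2E)-3-[4-(benzyloxy)-2-hydroxy-6-methoxy-5-methylphenyl]-1-phenylprop-2-en-1-one F5. Hydrogenation (H2, Pd/C), which also removes the remaining benzyl group, would give 3-(2,4-dihydroxy-6-methoxy-5-methylphenyl)-1-phenylpropan-1-one F6. Noyori asymmetric transfer hydrogenation with RuCl[(R,R)-TsDPEN](p-cymene) would give 4-[(3R)-3-hydroxy-3-phenylpropyl]-5-methoxy-6-methylbenzene-1,3-diol F7. Mitsunobu ring closure with inversion would come back to the route at 17.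

3. Step 13. Self-condensation of 9 through its own free C6 position, over-alkylation, or acid-induced ionisation of a benzylic O1–C2 bond may erode the yield. The fallback exchanges the roles so that the electrophile has no free ring position; it sets out from 8 and 17. Saponification of 8 (LiOH, THF–H2O) would give (2S)-7-hydroxy-5-methoxy-2-phenyl-3,4-dihydro-2H-chromene-8-carboxylic acid F8. Thermal decarboxylation (DMSO, 120 °C) would give (2S)-5-methoxy-2-phenyl-3,4-dihydro-2H-chromen-7-ol F9. A Mannich reaction of 17 (aqueous CH2O, Me2NH, EtOH) would give (2S)-8-[(dimethylamino)methyl]-5-methoxy-6-methyl-2-phenyl-3,4-dihydro-2H-chromen-7-ol F10. Heating F10 with excess F9 in toluene at 110 °C would release dimethylamine, form the ortho-quinone methide of fragment B and alkylate F9, returning to the route at 18. Attack through C8 of F9 is expected to be preferred, as in other electrophilic substitutions of 5,7-dioxygenated flavans, and a C6-linked isomer would be removed by chromatography.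

Further compounds
F1 | step 5 | methyl 2,6-dihydroxy-4-methoxy-3-[(1E)-3-oxo-3-phenylprop-1-en-1-yl]benzoate | COC(=O)c1c(O)cc(OC)c(/C=C/C(=O)c2ccccc2)c1O
F2 | step 5 | methyl 2,6-dihydroxy-4-methoxy-3-(3-oxo-3-phenylpropyl)benzoate | COC(=O)c1c(O)cc(OC)c(CCC(=O)c2ccccc2)c1O
F3 | step 5 | methyl 2,6-dihydroxy-3-[(3R)-3-hydroxy-3-phenylpropyl]-4-methoxybenzoate | COC(=O)c1c(O)cc(OC)c(CC[C@@H](O)c2ccccc2)c1O
F4 | step 11 | 4-(benzyloxy)-6-hydroxy-2-methoxy-3-methylbenzaldehyde | Cc1c(OCc2ccccc2)cc(O)c(C=O)c1OC
F5 | step 11 | (2E)-3-[4-(benzyloxy)-2-hydroxy-6-methoxy-5-methylphenyl]-1-phenylprop-2-en-1-one | Cc1c(OCc2ccccc2)cc(O)c(/C=C/C(=O)c2ccccc2)c1OC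
F6 | step 11 | 3-(2,4-dihydroxy-6-methoxy-5-methylphenyl)-1-phenylpropan-1-one | Cc1c(O)cc(O)c(CCC(=O)c2ccccc2)c1OC
F7 | step 11 | 4-[(3R)-3-hydroxy-3-phenylpropyl]-5-methoxy-6-methylbenzene-1,3-diol | Cc1c(O)cc(O)c(CC[C@@H](O)c2ccccc2)c1OC
F8 | step 13 | (2S)-7-hydroxy-5-methoxy-2-phenyl-3,4-dihydro-2H-chromene-8-carboxylic acid | OC(=O)c1c(O)cc(OC)c2CC[C@@H](c3ccccc3)Oc12
F9 | step 13 | (2S)-5-methoxy-2-phenyl-3,4-dihydro-2H-chromen-7-ol | COc1cc(O)cc2O[C@H](c3ccccc3)CCc12
F10 | step 13 | (2S)-8-[(dimethylamino)methyl]-5-methoxy-6-methyl-2-phenyl-3,4-dihydro-2H-chromen-7-ol | COc1c(C)c(O)c(CN(C)C)c2O[C@H](c3ccccc3)CCc12
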